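Ring B (C5–C10) of the eudesmane core carries at C7 a single exocyclic carbon, C11, which can be a carboxyl carbon before it becomes the carbinol. This C7–C11 pattern is used for a ring contraction. A seven-membered cyclic methyl enol ether fused to ring A reacts with tosyl azide. Nitrogen loss with 1,2-shift of a ring CH2 extrudes the methoxy carbon as the C11 ester while the six-membered ring forms. The precursor, a benzo[7]annulenone enol ether, comes from asymmetric conjugate addition/enolate alkylation of 3-methylcyclohexenone and ring-closing metathesis. Olefination with C5 epimerisation, hydration at C4, O-arylation of the tertiary alkoxide and two Suzuki couplings complete the honokiol ether.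

Key step: step 4

Remark: the SMILES is read as the natural eudesmane series (C10 methyl β, H-5 α, C7 side chain β, aryloxy at C4 α/equatorial), i.e. the cryptomeridiol ether of the 2-OH of honokiol; eudesmane numbering is used for ring positions.

Step 1
Reactants: 1 2-methoxyprop-1-ene
Product: 2 3-bromo-2-methoxyprop-1-ene
Conditions: NBS, excess 1 as solvent, cat. i-Pr2NEt, 0 °C → rt; distilled and used at once
Reagents that add atoms: N-bromosuccinimide, O=C1CCC(=O)N1Br
Why: Electrophilic bromination of the enol ether gives an oxocarbenium ion that loses a methyl proton, an allylic-type bromination that should give the 2-methoxyallyl bromide (an acetonyl equivalent) without a stereocentre.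

Step 2
Reactants: 3 3-methylcyclohex-2-en-1-one; 4 but-3-en-1-ylmagnesium bromide; 2 3-bromo-2-methoxyprop-1-ene
Product: 6 (3R)-3-(but-3-en-1-yl)-2-(2-methoxyprop-2-en-1-yl)-3-methylcyclohexan-1-one (both C2 epimers), via bromomagnesium enolate 5 (not isolated)
Conditions: Cu(OTf)2 (3 mol %), chiral C2-symmetric imidazolinium salt as NHC precursor (4 mol %, the enantiomer that gives the R centre), Et2O, −30 → 0 °C; then 2, DMPU, THF, 0 °C → rt; basic work-up
Reagents that add atoms: none
Why: Copper–NHC-catalysed asymmetric conjugate addition of the Grignard reagent to the β-substituted enone sets the quaternary C10 centre (R, face chosen by the chiral catalyst), and the regiodefined magnesium enolate is C-alkylated by the allylic bromide; the C5 configuration formed here does not matter because C5 is equilibrated in step 5.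

Step 3
Reactants: 6 (3R)-3-(but-3-en-1-yl)-2-(2-methoxyprop-2-en-1-yl)-3-methylcyclohexan-1-one
Product: 7 (4aR)-8-methoxy-4a-methyl-2,3,4,4a,5,6,9,9a-octahydro-1H-benzo[7]annulen-1-one (both C9a epimers)
Conditions: Grubbs second-generation catalyst (5 mol %), toluene (0.01 M), 70 °C; chromatography on Et3N-deactivated silica
Reagents that add atoms: none
Why: Ring-closing metathesis between the terminal alkene and the 1,1-disubstituted enol ether should close the seven-membered ring as its cyclic methyl enol ether with loss of ethene; no stereocentre is formed.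

Step 4
Reactants: 7 (4aR)-8-methoxy-4a-methyl-2,3,4,4a,5,6,9,9a-octahydro-1H-benzo[7]annulen-1-one
Product: 10 methyl (4aR)-4a-methyl-8-oxodecahydronaphthalene-2-carboxylate (epimers at C2 and C8a), via triazoline 8 (not isolated), via N-tosyl imidate 9 (not isolated)
Conditions: TsN3 (1.3 equiv), MeCN, 60 °C; then 1 M aq HCl, THF, rt
Reagents that add atoms: water, O (carbonyl oxygen of 10); tosyl azide, Cc1ccc(S(=O)(=O)N=[N+]=[N-])cc1 (its atoms are kept only in 8 and 9)
Why: The electron-rich enol ether adds tosyl azide in a regioselective [3+2] cycloaddition (terminal nitrogen to the CH carbon, sulfonylated nitrogen to the methoxy carbon) to give triazoline 8, which opens to a diazonium/sulfonamidate zwitterion; loss of N2 from the CH carbon is accompanied by 1,2-shift of the ring CH2 (C6) from the methoxy carbon, giving N-tosyl imidate 9, and dilute acid hydrolyses 9 to ester 10. The closest known reaction type is the ring contraction of 1-alkoxycycloalkenes (and enamines) with sulfonyl azides to imidates (amidines) of the next lower cycloalkanecarboxylic acid. The six-membered ring is closed not by a cyclisation but by this 1,2-alkyl shift onto the carbon that loses nitrogen, the seven-membered ring contracting by extrusion of the methoxy carbon, which becomes C11. C7 is the only new stereocentre; it is formed without useful control and, being α to the ester, is set later by equilibration in step 5, while C10 is untouched. The step needs chemoselectivity for the enol ether over the C4 ketone, which holds because sulfonyl azides do not react with ketones in the absence of base, and it needs migration of the ring bond rather than another group, which holds because the methoxy carbon bears no hydrogen and the ring bond is the one aligned anti to the departing N2. The carbon left in the ring lies between C6 and C8, so the ester can only end at C7.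

Step 5
Reactants: 10 methyl (4aR)-4a-methyl-8-oxodecahydronaphthalene-2-carboxylate
Product: 11 methyl (2R,4aR,8aS)-4a-methyl-8-methylidenedecahydronaphthalene-2-carboxylate
Conditions: Ph3PCH3Br, KOtBu, toluene, 80 °C; then NaOMe, MeOH, 60 °C
Reagents that add atoms: methylenetriphenylphosphorane, C=P(c1ccccc1)(c1ccccc1)c1ccccc1
Why: Wittig methylenation of the hindered ketone under basic conditions, in which C5 epimerises through the enolate and the less hindered trans-fused ketone should be olefinated faster (H-5 α, trans to the C10 methyl), followed by methoxide equilibration that places the C7 ester equatorial (7β); C5 and C7 are thus set relative to C10.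

Step 6
Reactants: 11 methyl (2R,4aR,8aS)-4a-methyl-8-methylidenedecahydronaphthalene-2-carboxylate
Product: 13 methyl (2R,4aR,8R,8aR)-8-hydroxy-4a,8-dimethyldecahydronaphthalene-2-carboxylate, via tertiary hydroperoxide 12 (not isolated)
Conditions: Mn(dpm)3 (10 mol %), PhSiH3, O2 (1 atm), i-PrOH/CH2Cl2, 0 °C → rt; then PPh3
Reagents that add atoms: dioxygen, O=O
Why: Mukaiyama hydration (metal-hydride hydrogen-atom transfer to the 1,1-disubstituted alkene, capture of the tertiary C4 radical by O2, reduction of the hydroperoxide) gives the Markovnikov alcohol, oxygen entering on the equatorial α face away from the syn-axial C10 methyl, so that C4 should be R (4α-OH, 4β-CH3).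

Step 7
Reactants: 14 4-bromo-2-chloro-1-iodobenzene; 15 1,3,5-trimethoxybenzene
Product: 17 (4-bromo-2-chlorophenyl)(2,4,6-trimethoxyphenyl)iodonium 4-methylbenzenesulfonate, via hydroxy(tosyloxy)iodoarene 16 (not isolated)
Conditions: mCPBA, TsOH·H2O, MeCN, 70 °C; then 15, rt
Reagents that add atoms: 4-methylbenzenesulfonic acid, Cc1ccc(S(=O)(=O)O)cc1 (tosylate counter-ion); mCPBA, O=C(OO)c1cccc(Cl)c1 (oxygen of 16 only)
Why: One-pot oxidation of the aryl iodide to the iodine(III) species and electrophilic aromatic substitution on trimethoxybenzene gives the unsymmetrical diaryliodonium salt, the trimethoxyphenyl group serving as the non-transferred ligand.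

Step 8
Reactants: 13 methyl (2R,4aR,8R,8aR)-8-hydroxy-4a,8-dimethyldecahydronaphthalene-2-carboxylate; 17 (4-bromo-2-chlorophenyl)(2,4,6-trimethoxyphenyl)iodonium 4-methylbenzenesulfonate
Product: 19 methyl (2R,4aR,8R,8aR)-8-(4-bromo-2-chlorophenoxy)-4a,8-dimethyldecahydronaphthalene-2-carboxylate, via sodium alkoxide 18 (not isolated)
Conditions: NaH (1.1 equiv), THF, 0 °C → rt; then 17, rt → 50 °C
Reagents that add atoms: none
Why: Metal-free O-arylation of a tertiary alkoxide with a diaryliodonium salt (ligand exchange at iodine(III), then ligand coupling) should transfer the electron-poorer ortho-substituted aryl group; the C4–O bond is not broken, so C4 keeps its configuration, and one equivalent of NaH deprotonates only the hydroxyl group.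

Step 9
Reactants: 19 methyl (2R,4aR,8R,8aR)-8-(4-bromo-2-chlorophenoxy)-4a,8-dimethyldecahydronaphthalene-2-carboxylate
Product: 21 2-[(2R,4aR,8R,8aR)-8-(4-bromo-2-chlorophenoxy)-4a,8-dimethyldecahydronaphthalen-2-yl]propan-2-ol, via methyl ketone 20 (not isolated)
Conditions: MeMgBr (4 equiv), THF, 0 °C → rt; aq NH4Cl
Reagents that add atoms: methylmagnesium bromide, C[Mg]Br
Why: Double Grignard addition to the methyl ester through the methyl ketone gives the C11 carbinol; aryl bromide and chloride are inert to MeMgBr at this temperature and no stereocentre is changed (C7 is no longer epimerisable afterwards).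

Step 10
Reactants: 21 2-[(2R,4aR,8R,8aR)-8-(4-bromo-2-chlorophenoxy)-4a,8-dimethyldecahydronaphthalen-2-yl]propan-2-ol
Product: 22 2-[(2R,4aR,8R,8aR)-8-[2-chloro-4-(prop-2-en-1-yl)phenoxy]-4a,8-dimethyldecahydronaphthalen-2-yl]propan-2-ol
Conditions: allylB(pin), Pd(dppf)Cl2 (5 mol %), CsF, THF, 65 °C
Reagents that add atoms: allylboronic acid pinacol ester, C=CCB1OC(C)(C)C(C)(C)O1
Why: Suzuki–Miyaura allylation should be selective for the C–Br bond over the hindered, less reactive C–Cl bond and places the allyl group para to the ether oxygen.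

Step 11
Reactants: 23 1-bromo-4-(prop-2-en-1-yloxy)benzene
Product: 24 4-bromo-2-(prop-2-en-1-yl)phenol
Conditions: N,N-diethylaniline, 200 °C
Reagents that add atoms: none
Why: Aromatic Claisen rearrangement ([3,3]-sigmatropic shift, then tautomerisation) moves the allyl group to the ortho carbon.

Step 12
Reactants: 24 4-bromo-2-(prop-2-en-1-yl)phenol
Product: 25 2-(prop-2-en-1-yl)-4-(4,4,5,5-tetramethyl-1,3,2-dioxaborolan-2-yl)phenol
Conditions: B2pin2, Pd(dppf)Cl2 (3 mol %), KOAc, 1,4-dioxane, 85 °C
Reagents that add atoms: bis(pinacolato)diboron, CC1(C)OB(B2OC(C)(C)C(C)(C)O2)OC1(C)C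
Why: Miyaura borylation of the aryl bromide; the free phenol and the allyl group should be tolerated under the weakly basic acetate conditions.

Step 13
Reactants: 22 2-[(2R,4aR,8R,8aR)-8-[2-chloro-4-(prop-2-en-1-yl)phenoxy]-4a,8-dimethyldecahydronaphthalen-2-yl]propan-2-ol; 25 2-(prop-2-en-1-yl)-4-(4,4,5,5-tetramethyl-1,3,2-dioxaborolan-2-yl)phenol
Product: 26 2-[(2R,4aR,8R,8aR)-8-{[4'-hydroxy-3',5-di(prop-2-en-1-yl)-[1,1'-biphenyl]-2-yl]oxy}-4a,8-dimethyldecahydronaphthalen-2-yl]propan-2-ol (target)
Conditions: XPhos Pd G3 (5 mol %), K3PO4, 1,4-dioxane/H2O, 90 °C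
Reagents that add atoms: none
Why: Suzuki–Miyaura biaryl coupling of the electron-rich ortho-alkoxy aryl chloride with a bulky biarylphosphine palladium catalyst should join the two rings ortho to the ether oxygen and give the target without protecting groups.

Compound list
1 | 2-methoxyprop-1-ene | COC(C)=C | starting material
2 | 3-bromo-2-methoxyprop-1-ene | COC(=C)CBr | intermediate
3 | 3-methylcyclohex-2-en-1-one | CC1=CC(=O)CCC1 | starting material
4 | but-3-en-1-ylmagnesium bromide | C=CCC[Mg]Br | starting material
5 | bromomagnesium (3R)-3-(but-3-en-1-yl)-3-methylcyclohex-1-en-1-olate | C=CCC[C@@]1(C)CCCC(O[Mg]Br)=C1 | intermediate (not isolated)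
6 | (3R)-3-(but-3-en-1-yl)-2-(2-methoxyprop-2-en-1-yl)-3-methylcyclohexan-1-one, both C2 epimers | O=C1CCC[C@](C)(CCC=C)C1CC(OC)=C | intermediate
7 | (4aR)-8-methoxy-4a-methyl-2,3,4,4a,5,6,9,9a-octahydro-1H-benzo[7]annulen-1-one, both C9a epimers | O=C1CCC[C@]2(C)CCC=C(OC)CC12 | intermediate
8 | 1-tosyl-1,2,3-triazoline cycloadduct of 7 (N-tosyl nitrogen on the methoxy carbon) | O=C1CCC[C@]2(C)CCC3N=NN(S(=O)(=O)c4ccc(C)cc4)C3(OC)CC12 | intermediate (not isolated)
9 | methyl (4aR)-4a-methyl-N-(4-methylbenzenesulfonyl)-8-oxodecahydronaphthalene-2-carboximidate | O=C1CCC[C@]2(C)CCC(C(OC)=NS(=O)(=O)c3ccc(C)cc3)CC12 | intermediate (not isolated)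
10 | methyl (4aR)-4a-methyl-8-oxodecahydronaphthalene-2-carboxylate, epimers at C2 and C8a | O=C1CCC[C@]2(C)CCC(C(=O)OC)CC12 | intermediate
11 | methyl (2R,4aR,8aS)-4a-methyl-8-methylidenedecahydronaphthalene-2-carboxylate | C=C2CCC[C@]3(C)CC[C@@H](C(=O)OC)C[C@H]32 | intermediate
12 | methyl (2R,4aR,8R,8aR)-8-hydroperoxy-4a,8-dimethyldecahydronaphthalene-2-carboxylate | OO[C@]2(C)CCC[C@]3(C)CC[C@@H](C(=O)OC)C[C@H]32 | intermediate (not isolated)
13 | methyl (2R,4aR,8R,8aR)-8-hydroxy-4a,8-dimethyldecahydronaphthalene-2-carboxylate | O[C@]2(C)CCC[C@]3(C)CC[C@@H](C(=O)OC)C[C@H]32 | intermediate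
14 | 4-bromo-2-chloro-1-iodobenzene | Clc1cc(Br)ccc1I | starting material
15 | 1,3,5-trimethoxybenzene | COc1cc(OC)cc(OC)c1 | starting material
16 | 4-bromo-2-chloro-1-[hydroxy(tosyloxy)-λ3-iodanyl]benzene | OI(OS(=O)(=O)c1ccc(C)cc1)c1ccc(Br)cc1Cl | intermediate (not isolated)
17 | (4-bromo-2-chlorophenyl)(2,4,6-trimethoxyphenyl)iodonium 4-methylbenzenesulfonate | COc1cc(OC)c([I+]c2ccc(Br)cc2Cl)c(OC)c1.Cc1ccc(S(=O)(=O)[O-])cc1 | intermediate
18 | sodium alkoxide of 13 | [Na+].[O-][C@]2(C)CCC[C@]3(C)CC[C@@H](C(=O)OC)C[C@H]32 | intermediate (not isolated)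
19 | methyl (2R,4aR,8R,8aR)-8-(4-bromo-2-chlorophenoxy)-4a,8-dimethyldecahydronaphthalene-2-carboxylate | Clc1cc(Br)ccc1O[C@]2(C)CCC[C@]3(C)CC[C@@H](C(=O)OC)C[C@H]32 | intermediate
20 | 1-[(2R,4aR,8R,8aR)-8-(4-bromo-2-chlorophenoxy)-4a,8-dimethyldecahydronaphthalen-2-yl]ethan-1-one | Clc1cc(Br)ccc1O[C@]2(C)CCC[C@]3(C)CC[C@@H](C(C)=O)C[C@H]32 | intermediate (not isolated)
21 | 2-[(2R,4aR,8R,8aR)-8-(4-bromo-2-chlorophenoxy)-4a,8-dimethyldecahydronaphthalen-2-yl]propan-2-ol | Clc1cc(Br)ccc1O[C@]2(C)CCC[C@]3(C)CC[C@@H](C(C)(C)O)C[C@H]32 | intermediate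
22 | 2-[(2R,4aR,8R,8aR)-8-[2-chloro-4-(prop-2-en-1-yl)phenoxy]-4a,8-dimethyldecahydronaphthalen-2-yl]propan-2-ol | C=CCc1ccc(O[C@]2(C)CCC[C@]3(C)CC[C@@H](C(C)(C)O)C[C@H]32)c(Cl)c1 | intermediate
23 | 1-bromo-4-(prop-2-en-1-yloxy)benzene | C=CCOc1ccc(Br)cc1 | starting material
24 | 4-bromo-2-(prop-2-en-1-yl)phenol | C=CCc1cc(Br)ccc1O | intermediate
25 | 2-(prop-2-en-1-yl)-4-(4,4,5,5-tetramethyl-1,3,2-dioxaborolan-2-yl)phenol | C=CCc1cc(B2OC(C)(C)C(C)(C)O2)ccc1O | intermediate
26 | 2-[(2R,4aR,8R,8aR)-8-{[4'-hydroxy-3',5-di(prop-2-en-1-yl)-[1,1'-biphenyl]-2-yl]oxy}-4a,8-dimethyldecahydronaphthalen-2-yl]propan-2-ol | C=CCc1ccc(O[C@]2(C)CCC[C@]3(C)CC[C@@H](C(C)(C)O)C[C@H]32)c(-c2ccc(O)c(CC=C)c2)c1 | target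

Total step count: 13. Longest linear sequence: 10 steps (steps 1, 2, 3, 4, 5, 6, 8, 9, 10, 13), or 9 counted from 3-methylcyclohex-2-en-1-one.

Steps most likely to fail, each with one fallback:

Step 4 (key step). The cycloaddition of the sulfonyl azide to the hindered trisubstituted enol ether may be slow, or the enol ether may be lost by hydrolysis before the ring shift. The fallback moves the contraction to an alkene oxythallation and sets out from 3 (with 4). The same conjugate addition is followed by trapping of the enolate with allyl bromide to give (3R)-3-(but-3-en-1-yl)-3-methyl-2-(prop-2-en-1-yl)cyclohexan-1-one F1. Ring-closing metathesis gives the cycloheptene (4aR)-4a-methyl-2,3,4,4a,5,6,9,9a-octahydro-1H-benzo[7]annulen-1-one F2. Thallium(III) nitrate in methanol/trimethyl orthoformate contracts the cycloheptene to (4aR)-7-(dimethoxymethyl)-4a-methyloctahydronaphthalen-1(2H)-one F3; either alkene carbon may be extruded, and both modes leave the acetal carbon on the atom between C6 and C8. Ozone then oxidises the acetal C–H to the methyl ester, which is 10, where the fallback rejoins the route.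

Step 8. Ligand coupling at iodine may fail for the hindered tertiary alkoxide, or base-induced aryne formation from the iodonium salt may scramble the substitution pattern of the aryl group. The fallback sets out from 11 and adds commercial 4-bromo-2-chlorophenol across the exocyclic alkene under kinetic acid catalysis (cat. TfOH, CH2Cl2, −78 °C; Markovnikov O-alkylation, as for tert-butyl aryl ethers from isobutene). The phenol should take the C4 cation from the equatorial α face. This gives 19 directly, bypasses steps 6–8 and makes no new compound (F0).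

Step 5. Olefination may outpace C5 epimerisation, so that stereoconvergence to the trans ring fusion is incomplete. The fallback sets out from 10. It is equilibrated with NaOMe/MeOH and the trans-fused, C7-equatorial keto ester methyl (2R,4aR,8aR)-4a-methyl-8-oxodecahydronaphthalene-2-carboxylate F4 is separated by chromatography, the cis-fused material being returned to the same equilibration. F4 is methylenated under non-basic Takai–Lombardo conditions (Zn, CH2Br2, TiCl4), which do not enolise the ketone, and the route is rejoined at 11.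

Further compounds
F1 | step 4 | (3R)-3-(but-3-en-1-yl)-3-methyl-2-(prop-2-en-1-yl)cyclohexan-1-one | O=C1CCC[C@](C)(CCC=C)C1CC=C
F2 | step 4 | (4aR)-4a-methyl-2,3,4,4a,5,6,9,9a-octahydro-1H-benzo[7]annulen-1-one | O=C1CCC[C@]2(C)CCC=CCC12
F3 | step 4 | (4aR)-7-(dimethoxymethyl)-4a-methyloctahydronaphthalen-1(2H)-one | O=C1CCC[C@]2(C)CCC(C(OC)OC)CC12
F0 | step 8 | none | none
F4 | step 5 | methyl (2R,4aR,8aR)-4a-methyl-8-oxodecahydronaphthalene-2-carboxylate | O=C2CCC[C@]3(C)CC[C@@H](C(=O)OC)C[C@H]32
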